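## Retrosynthetic overview

1. Labels: ring A = benzo ring of the benzofuran, ring B = 2-aryl group, ring C = resorcinol ring, ring D = aryl on the stereocentre; C8 = diarylmethine stereocentre (S by CIP for the given SMILES), C9 = ketone carbon.
2. Hopeafuran 28 ⇐ penta-O-benzyl ketone 27 (hydrogenolysis) ⇐ alcohol 26 (oxidation); the epimerisable α,α-diaryl ketone exists only in the last two steps.
3. Seven-membered ring closed last through the C9–C4 bond: intramolecular aryl iodide/aldehyde coupling of 24.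
4. Benzofuran C3–ring C bond by Suzuki coupling of boronate 14 with 3-iodobenzofuran 20; the furan ring is formed first, by alkyne iodocyclisation on the ring A fragment.
5. Key disconnection: the C8–ring C bond, made by an enantioselective intermolecular Michael addition of phenol 5 to nitroalkene 4. The phenol OH then becomes the triflate/boronate handle and the CH2NO2 carbon becomes C9.

The squaramide in step 2 is chosen from the pseudo-enantiomeric pair so that the S adduct 6 is formed.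

Compounds 5, 15 and 17 are taken as catalogue materials. The route is designed from general reactivity and analogy; no step has been run on these substrates.

## Route

Step 1
Reactants: 1 4-(benzyloxy)benzaldehyde; 2 nitromethane
Product: 4 1-(benzyloxy)-4-[(E)-2-nitroethenyl]benzene, via nitroaldol 3 (not isolated)
Conditions: NH4OAc, AcOH, 100 °C
Reagents that add atoms: none
Why: Henry (nitroaldol) condensation; the nitroaldol dehydrates in hot acetic acid to the conjugated, thermodynamically favoured E-nitroalkene, and the benzyl ether is inert.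

Step 2
Reactants: 4 1-(benzyloxy)-4-[(E)-2-nitroethenyl]benzene; 5 3,5-bis(benzyloxy)phenol (1.5 equiv)
Product: 6 3,5-bis(benzyloxy)-2-[(1S)-1-[4-(benzyloxy)phenyl]-2-nitroethyl]phenol
Conditions: N-[3,5-bis(trifluoromethyl)phenyl]squaramide of 9-amino-9-deoxyepiquinidine or 9-amino-9-deoxyepiquinine (10 mol%; one pseudo-enantiomer, chosen for the drawn configuration), CH2Cl2, −20 °C; one recrystallisation
Reagents that add atoms: none
Why: Organocatalytic asymmetric Michael addition (Friedel–Crafts type): the squaramide N–H groups bind the nitro group and the quinuclidine nitrogen activates the phenol O–H, so the carbon ortho to OH (both ortho positions are equivalent) attacks one face of the nitroalkene and sets C8 as S, while excess phenol suppresses double alkylation.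

Step 3
Reactants: 6 3,5-bis(benzyloxy)-2-[(1S)-1-[4-(benzyloxy)phenyl]-2-nitroethyl]phenol
Product: 7 3,5-bis(benzyloxy)-2-[(1S)-1-[4-(benzyloxy)phenyl]-2-nitroethyl]phenyl trifluoromethanesulfonate
Conditions: Tf2O, pyridine, CH2Cl2, −20 to 0 °C
Reagents that add atoms: trifluoromethanesulfonic anhydride, O=S(=O)(OS(=O)(=O)C(F)(F)F)C(F)(F)F
Why: O-sulfonylation of the phenol turns the directing OH into a cross-coupling handle and protects the ring from nitrosation in the next step; cold pyridine leaves the nitroalkane and C8 untouched.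

Step 4
Reactants: 7 3,5-bis(benzyloxy)-2-[(1S)-1-[4-(benzyloxy)phenyl]-2-nitroethyl]phenyl trifluoromethanesulfonate
Product: 11 (2S)-2-[2,4-bis(benzyloxy)-6-{[(trifluoromethyl)sulfonyl]oxy}phenyl]-2-[4-(benzyloxy)phenyl]acetic acid, via nitrolic acid 8 (not isolated), via nitrile oxide 9 (not isolated), via hydroxamic acid 10 (not isolated)
Conditions: NaNO2, AcOH, DMSO, 35 °C
Reagents that add atoms: sodium nitrite, O=N[O-].[Na+]; water, O (together they supply the carboxyl oxygens)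
Why: Nitrite-mediated Nef-type oxidation of a primary nitroalkane to the carboxylic acid (nitrosation, loss of nitrite, hydration, nitrosative cleavage) runs in weakly acidic medium at 35 °C, so the C8–H is not exchanged and the triflate and benzyl ethers survive.

Step 5
Reactants: 11 (2S)-2-[2,4-bis(benzyloxy)-6-{[(trifluoromethyl)sulfonyl]oxy}phenyl]-2-[4-(benzyloxy)phenyl]acetic acid
Product: 12 3,5-bis(benzyloxy)-2-[(1S)-1-[4-(benzyloxy)phenyl]-2-hydroxyethyl]phenyl trifluoromethanesulfonate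
Conditions: BH3·SMe2, THF, 0 °C to rt; MeOH then aqueous work-up
Reagents that add atoms: none
Why: Chemoselective borane reduction of the carboxylic acid (electrophilic hydride, no base) gives the primary alcohol without touching the aryl triflate or benzyl ethers, and C8 cannot epimerise at this oxidation level.

Step 6
Reactants: 12 3,5-bis(benzyloxy)-2-[(1S)-1-[4-(benzyloxy)phenyl]-2-hydroxyethyl]phenyl trifluoromethanesulfonate
Product: 13 3,5-bis(benzyloxy)-2-[(1S)-1-[4-(benzyloxy)phenyl]-2-{[tert-butyl(dimethyl)silyl]oxy}ethyl]phenyl trifluoromethanesulfonate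
Conditions: TBSCl, imidazole, DMF, rt
Reagents that add atoms: tert-butyldimethylsilyl chloride, CC(C)(C)[Si](C)(C)Cl
Why: Standard silylation of a primary alcohol; masking the OH prevents palladium alkoxide side reactions in the couplings that follow.

Step 7
Reactants: 13 3,5-bis(benzyloxy)-2-[(1S)-1-[4-(benzyloxy)phenyl]-2-{[tert-butyl(dimethyl)silyl]oxy}ethyl]phenyl trifluoromethanesulfonate
Product: 14 {(2S)-2-[2,4-bis(benzyloxy)-6-(4,4,5,5-tetramethyl-1,3,2-dioxaborolan-2-yl)phenyl]-2-[4-(benzyloxy)phenyl]ethoxy}(tert-butyl)dimethylsilane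
Conditions: B2pin2, Pd(dppf)Cl2 (dppf = 1,1'-bis(diphenylphosphino)ferrocene), KOAc, 1,4-dioxane, 90 °C
Reagents that add atoms: bis(pinacolato)diboron, CC1(C)OB(OC1(C)C)B1OC(C)(C)C(C)(C)O1
Why: Miyaura borylation of the aryl triflate; the mild acetate base and bidentate ligand favour boryl transfer over C–H arylation of ring D, and the silyl and benzyl ethers are inert.

Step 8
Reactants: 15 1,3-bis(benzyloxy)-5-bromobenzene
Product: 16 1,5-bis(benzyloxy)-3-bromo-2-iodobenzene
Conditions: N-iodosuccinimide, CF3CO2H (cat.), MeCN, 0 °C to rt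
Reagents that add atoms: N-iodosuccinimide, O=C1CCC(=O)N1I
Why: Electrophilic aromatic iodination goes para to one benzyloxy group and ortho to the other, next to bromine, because the position between the two benzyloxy groups is more hindered; this puts iodine at the future C3a.

Step 9
Reactants: 16 1,5-bis(benzyloxy)-3-bromo-2-iodobenzene; 17 1-(benzyloxy)-4-ethynylbenzene
Product: 18 1,5-bis(benzyloxy)-2-{[4-(benzyloxy)phenyl]ethynyl}-3-bromobenzene
Conditions: Pd(PPh3)2Cl2, CuI, Et3N, THF, 50 °C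
Reagents that add atoms: none
Why: Sonogashira coupling is selective for the C–I bond over C–Br at this temperature and installs the ring B alkyne.

Step 10
Reactants: 18 1,5-bis(benzyloxy)-2-{[4-(benzyloxy)phenyl]ethynyl}-3-bromobenzene
Product: 20 6-(benzyloxy)-2-[4-(benzyloxy)phenyl]-4-bromo-3-iodo-1-benzofuran, via benzofuranium iodide 19 (not isolated)
Conditions: I2, CH2Cl2, rt; aq. Na2S2O3 work-up
Reagents that add atoms: iodine, II
Why: Iodocyclisation (5-endo-dig electrophilic cyclisation): iodine activates the alkyne, the ortho benzyloxy oxygen closes the furan ring, and iodide removes the O-benzyl group from the oxonium ion as benzyl iodide, leaving bromine at C4 and iodine at C3.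

Step 11
Reactants: 14 {(2S)-2-[2,4-bis(benzyloxy)-6-(4,4,5,5-tetramethyl-1,3,2-dioxaborolan-2-yl)phenyl]-2-[4-(benzyloxy)phenyl]ethoxy}(tert-butyl)dimethylsilane; 20 6-(benzyloxy)-2-[4-(benzyloxy)phenyl]-4-bromo-3-iodo-1-benzofuran
Product: 21 {(2S)-2-[2,4-bis(benzyloxy)-6-{6-(benzyloxy)-2-[4-(benzyloxy)phenyl]-4-bromo-1-benzofuran-3-yl}phenyl]-2-[4-(benzyloxy)phenyl]ethoxy}(tert-butyl)dimethylsilane
Conditions: Pd(dppf)Cl2, Cs2CO3, 1,4-dioxane/H2O (10:1), 80 °C
Reagents that add atoms: none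
Why: Suzuki–Miyaura coupling at the more reactive C3–I bond (the hindered C4–Br reacts more slowly) joins ring C to the benzofuran, and C8 carries no acidifying group, so the basic conditions cannot epimerise it.

Step 12
Reactants: 21 {(2S)-2-[2,4-bis(benzyloxy)-6-{6-(benzyloxy)-2-[4-(benzyloxy)phenyl]-4-bromo-1-benzofuran-3-yl}phenyl]-2-[4-(benzyloxy)phenyl]ethoxy}(tert-butyl)dimethylsilane
Product: 22 {(2S)-2-[2,4-bis(benzyloxy)-6-{6-(benzyloxy)-2-[4-(benzyloxy)phenyl]-4-iodo-1-benzofuran-3-yl}phenyl]-2-[4-(benzyloxy)phenyl]ethoxy}(tert-butyl)dimethylsilane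
Conditions: CuI (10 mol%), NaI, trans-N,N'-dimethylcyclohexane-1,2-diamine, 1,4-dioxane, 110 °C
Reagents that add atoms: sodium iodide, [Na+].[I-]
Why: Copper-catalysed aromatic Finkelstein halogen exchange, driven by precipitation of NaBr, converts the aryl bromide into the iodide needed for the chromium-mediated ring closure.

Step 13
Reactants: 22 {(2S)-2-[2,4-bis(benzyloxy)-6-{6-(benzyloxy)-2-[4-(benzyloxy)phenyl]-4-iodo-1-benzofuran-3-yl}phenyl]-2-[4-(benzyloxy)phenyl]ethoxy}(tert-butyl)dimethylsilane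
Product: 23 (2S)-2-[2,4-bis(benzyloxy)-6-{6-(benzyloxy)-2-[4-(benzyloxy)phenyl]-4-iodo-1-benzofuran-3-yl}phenyl]-2-[4-(benzyloxy)phenyl]ethanol
Conditions: HF·pyridine, pyridine/THF, 0 °C to rt
Reagents that add atoms: none
Why: Fluoride-induced desilylation under buffered conditions frees the primary alcohol without affecting the aryl iodide or benzyl ethers.

Step 14
Reactants: 23 (2S)-2-[2,4-bis(benzyloxy)-6-{6-(benzyloxy)-2-[4-(benzyloxy)phenyl]-4-iodo-1-benzofuran-3-yl}phenyl]-2-[4-(benzyloxy)phenyl]ethanol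
Product: 24 (2S)-2-[2,4-bis(benzyloxy)-6-{6-(benzyloxy)-2-[4-(benzyloxy)phenyl]-4-iodo-1-benzofuran-3-yl}phenyl]-2-[4-(benzyloxy)phenyl]acetaldehyde
Conditions: Dess–Martin periodinane, NaHCO3, CH2Cl2, 0 °C, 30 min; filtered cold and used at once
Reagents that add atoms: none
Why: Dess–Martin oxidation under buffered non-basic conditions at 0 °C gives the enolisable α,α-diaryl aldehyde, which is carried forward immediately to keep C8 intact.

Step 15
Reactants: 24 (2S)-2-[2,4-bis(benzyloxy)-6-{6-(benzyloxy)-2-[4-(benzyloxy)phenyl]-4-iodo-1-benzofuran-3-yl}phenyl]-2-[4-(benzyloxy)phenyl]acetaldehyde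
Product: 26 penta-O-benzyl C9 alcohol of hopeafuran (8S; both C9 epimers), via arylchromium dichloride 25 (not isolated)
Conditions: CrCl2 (6 equiv), NiCl2 (2 mol%), degassed DMF, rt, high dilution
Reagents that add atoms: none
Why: Intramolecular Nozaki–Hiyama–Kishi reaction: nickel-catalysed formation of a weakly basic arylchromium species that adds to the aldehyde closes the seven-membered ring without enolising the aldehyde, and the unselective new carbinol centre C9 is removed by the next oxidation.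

Step 16
Reactants: 26 penta-O-benzyl C9 alcohol of hopeafuran (8S; both C9 epimers)
Product: 27 (8S)-penta-O-benzylhopeafuran
Conditions: Dess–Martin periodinane, NaHCO3, CH2Cl2, 0 °C to rt
Reagents that add atoms: none
Why: Dess–Martin oxidation of the benzylic secondary alcohol gives the aryl ketone under buffered non-basic conditions that do not enolise C8, and both C9 epimers converge on one ketone.

Step 17
Reactants: 27 (8S)-penta-O-benzylhopeafuran
Product: 28 hopeafuran (8S)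
Conditions: H2 (1 atm), 10% Pd/C, EtOAc/THF, rt; filtration and evaporation below 30 °C, neutral chromatography
Reagents that add atoms: none
Why: Hydrogenolysis of the five benzyl aryl ethers under neutral conditions at room temperature is much faster than reduction of the hindered aryl ketone or the tetrasubstituted benzofuran, and it avoids the acid or base that could racemise C8.

## Compound list

1 | 4-(benzyloxy)benzaldehyde | O=Cc1ccc(OCc2ccccc2)cc1 | starting material
2 | nitromethane | C[N+](=O)[O-] | starting material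
3 | 1-[4-(benzyloxy)phenyl]-2-nitroethanol (racemic nitroaldol, not isolated) | OC(C[N+](=O)[O-])c1ccc(OCc2ccccc2)cc1 | intermediate
4 | 1-(benzyloxy)-4-[(E)-2-nitroethenyl]benzene | [O-][N+](=O)/C=C/c1ccc(OCc2ccccc2)cc1 | intermediate
5 | 3,5-bis(benzyloxy)phenol | Oc1cc(OCc2ccccc2)cc(OCc2ccccc2)c1 | starting material
6 | 3,5-bis(benzyloxy)-2-[(1S)-1-[4-(benzyloxy)phenyl]-2-nitroethyl]phenol | [O-][N+](=O)C[C@@H](c1ccc(OCc2ccccc2)cc1)c1c(O)cc(OCc2ccccc2)cc1OCc1ccccc1 | intermediate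
7 | 3,5-bis(benzyloxy)-2-[(1S)-1-[4-(benzyloxy)phenyl]-2-nitroethyl]phenyl trifluoromethanesulfonate | [O-][N+](=O)C[C@@H](c1ccc(OCc2ccccc2)cc1)c1c(OS(=O)(=O)C(F)(F)F)cc(OCc2ccccc2)cc1OCc1ccccc1 | intermediate
8 | 3,5-bis(benzyloxy)-2-[(1S)-1-[4-(benzyloxy)phenyl]-2-(hydroxyimino)-2-nitroethyl]phenyl trifluoromethanesulfonate (nitrolic acid, not isolated) | ON=C([N+](=O)[O-])[C@@H](c1ccc(OCc2ccccc2)cc1)c1c(OS(=O)(=O)C(F)(F)F)cc(OCc2ccccc2)cc1OCc1ccccc1 | intermediate
9 | (2S)-2-[2,4-bis(benzyloxy)-6-{[(trifluoromethyl)sulfonyl]oxy}phenyl]-2-[4-(benzyloxy)phenyl]acetonitrile N-oxide (not isolated) | [O-][N+]#C[C@@H](c1ccc(OCc2ccccc2)cc1)c1c(OS(=O)(=O)C(F)(F)F)cc(OCc2ccccc2)cc1OCc1ccccc1 | intermediate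
10 | (2S)-2-[2,4-bis(benzyloxy)-6-{[(trifluoromethyl)sulfonyl]oxy}phenyl]-2-[4-(benzyloxy)phenyl]-N-hydroxyacetamide (hydroxamic acid, not isolated) | ONC(=O)[C@@H](c1ccc(OCc2ccccc2)cc1)c1c(OS(=O)(=O)C(F)(F)F)cc(OCc2ccccc2)cc1OCc1ccccc1 | intermediate
11 | (2S)-2-[2,4-bis(benzyloxy)-6-{[(trifluoromethyl)sulfonyl]oxy}phenyl]-2-[4-(benzyloxy)phenyl]acetic acid | OC(=O)[C@@H](c1ccc(OCc2ccccc2)cc1)c1c(OS(=O)(=O)C(F)(F)F)cc(OCc2ccccc2)cc1OCc1ccccc1 | intermediate
12 | 3,5-bis(benzyloxy)-2-[(1S)-1-[4-(benzyloxy)phenyl]-2-hydroxyethyl]phenyl trifluoromethanesulfonate | OC[C@@H](c1ccc(OCc2ccccc2)cc1)c1c(OS(=O)(=O)C(F)(F)F)cc(OCc2ccccc2)cc1OCc1ccccc1 | intermediate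
13 | 3,5-bis(benzyloxy)-2-[(1S)-1-[4-(benzyloxy)phenyl]-2-{[tert-butyl(dimethyl)silyl]oxy}ethyl]phenyl trifluoromethanesulfonate | CC(C)(C)[Si](C)(C)OC[C@@H](c1ccc(OCc2ccccc2)cc1)c1c(OS(=O)(=O)C(F)(F)F)cc(OCc2ccccc2)cc1OCc1ccccc1 | intermediate
14 | {(2S)-2-[2,4-bis(benzyloxy)-6-(4,4,5,5-tetramethyl-1,3,2-dioxaborolan-2-yl)phenyl]-2-[4-(benzyloxy)phenyl]ethoxy}(tert-butyl)dimethylsilane | CC(C)(C)[Si](C)(C)OC[C@@H](c1ccc(OCc2ccccc2)cc1)c1c(B2OC(C)(C)C(C)(C)O2)cc(OCc2ccccc2)cc1OCc1ccccc1 | intermediate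
15 | 1,3-bis(benzyloxy)-5-bromobenzene | Brc1cc(OCc2ccccc2)cc(OCc2ccccc2)c1 | starting material
16 | 1,5-bis(benzyloxy)-3-bromo-2-iodobenzene | Brc1cc(OCc2ccccc2)cc(OCc2ccccc2)c1I | intermediate
17 | 1-(benzyloxy)-4-ethynylbenzene | C#Cc1ccc(OCc2ccccc2)cc1 | starting material
18 | 1,5-bis(benzyloxy)-2-{[4-(benzyloxy)phenyl]ethynyl}-3-bromobenzene | Brc1cc(OCc2ccccc2)cc(OCc2ccccc2)c1C#Cc1ccc(OCc2ccccc2)cc1 | intermediate
19 | 1-benzyl-6-(benzyloxy)-2-[4-(benzyloxy)phenyl]-4-bromo-3-iodo-1-benzofuran-1-ium iodide (not isolated) | Brc1cc(OCc2ccccc2)cc2[o+](Cc3ccccc3)c(-c3ccc(OCc4ccccc4)cc3)c(I)c12.[I-] | intermediate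
20 | 6-(benzyloxy)-2-[4-(benzyloxy)phenyl]-4-bromo-3-iodo-1-benzofuran | Brc1cc(OCc2ccccc2)cc2oc(-c3ccc(OCc4ccccc4)cc3)c(I)c12 | intermediate
21 | {(2S)-2-[2,4-bis(benzyloxy)-6-{6-(benzyloxy)-2-[4-(benzyloxy)phenyl]-4-bromo-1-benzofuran-3-yl}phenyl]-2-[4-(benzyloxy)phenyl]ethoxy}(tert-butyl)dimethylsilane (biaryl rotamers possible) | CC(C)(C)[Si](C)(C)OC[C@@H](c1ccc(OCc2ccccc2)cc1)c1c(OCc2ccccc2)cc(OCc2ccccc2)cc1-c1c(-c2ccc(OCc3ccccc3)cc2)oc2cc(OCc3ccccc3)cc(Br)c12 | intermediate
22 | {(2S)-2-[2,4-bis(benzyloxy)-6-{6-(benzyloxy)-2-[4-(benzyloxy)phenyl]-4-iodo-1-benzofuran-3-yl}phenyl]-2-[4-(benzyloxy)phenyl]ethoxy}(tert-butyl)dimethylsilane | CC(C)(C)[Si](C)(C)OC[C@@H](c1ccc(OCc2ccccc2)cc1)c1c(OCc2ccccc2)cc(OCc2ccccc2)cc1-c1c(-c2ccc(OCc3ccccc3)cc2)oc2cc(OCc3ccccc3)cc(I)c12 | intermediate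
23 | (2S)-2-[2,4-bis(benzyloxy)-6-{6-(benzyloxy)-2-[4-(benzyloxy)phenyl]-4-iodo-1-benzofuran-3-yl}phenyl]-2-[4-(benzyloxy)phenyl]ethanol | OC[C@@H](c1ccc(OCc2ccccc2)cc1)c1c(OCc2ccccc2)cc(OCc2ccccc2)cc1-c1c(-c2ccc(OCc3ccccc3)cc2)oc2cc(OCc3ccccc3)cc(I)c12 | intermediate
24 | (2S)-2-[2,4-bis(benzyloxy)-6-{6-(benzyloxy)-2-[4-(benzyloxy)phenyl]-4-iodo-1-benzofuran-3-yl}phenyl]-2-[4-(benzyloxy)phenyl]acetaldehyde | O=C[C@@H](c1ccc(OCc2ccccc2)cc1)c1c(OCc2ccccc2)cc(OCc2ccccc2)cc1-c1c(-c2ccc(OCc3ccccc3)cc2)oc2cc(OCc3ccccc3)cc(I)c12 | intermediate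
25 | arylchromium dichloride of 24: CrCl2 unit (trivalent chromium) in place of iodine at benzofuran C4 (not isolated) | O=C[C@@H](c1ccc(OCc2ccccc2)cc1)c1c(OCc2ccccc2)cc(OCc2ccccc2)cc1-c1c(-c2ccc(OCc3ccccc3)cc2)oc2cc(OCc3ccccc3)cc([Cr](Cl)Cl)c12 | intermediate
26 | penta-O-benzyl C9 alcohol of hopeafuran: the seven-membered-ring ketone carbon as CH(OH), both epimers, S at C8 | OC1c2cc(OCc3ccccc3)cc3oc(-c4ccc(OCc5ccccc5)cc4)c(c23)-c2cc(OCc3ccccc3)cc(OCc3ccccc3)c2[C@@H]1c1ccc(OCc2ccccc2)cc1 | intermediate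
27 | (8S)-penta-O-benzylhopeafuran: hopeafuran with all five phenols as benzyl ethers | O=C1c2cc(OCc3ccccc3)cc3oc(-c4ccc(OCc5ccccc5)cc4)c(c23)-c2cc(OCc3ccccc3)cc(OCc3ccccc3)c2[C@@H]1c1ccc(OCc2ccccc2)cc1 | intermediate
28 | hopeafuran, S at the diarylmethine carbon C8 | O=C1c2cc(O)cc3oc(-c4ccc(O)cc4)c(c23)-c2cc(O)cc(O)c2[C@@H]1c1ccc(O)cc1 | target

## Step count and risks

Total step count: 17. Longest linear sequence: 14 steps (steps 1 to 7, then 11 to 17). The benzofuran fragment 20 takes 3 steps (8 to 10).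

The three steps most likely to fail:

Step 2 (Michael addition). The risks are attack para to the OH, double alkylation, or insufficient ee. The fallback sets the same stereocentre by rhodium-catalysed asymmetric conjugate arylation, with the roles of the two aryl groups exchanged. It sets out from 5: ortho-formylation with MgCl2, Et3N and paraformaldehyde gives 2,4-bis(benzyloxy)-6-hydroxybenzaldehyde F1; Tf2O and pyridine give 3,5-bis(benzyloxy)-2-formylphenyl trifluoromethanesulfonate F2; Henry condensation with 2 (NH4OAc, AcOH) gives 3,5-bis(benzyloxy)-2-[(E)-2-nitroethenyl]phenyl trifluoromethanesulfonate F3; addition of 4-(benzyloxy)phenylboronic acid with [Rh(C2H4)2Cl]2, a chiral bicyclic diene ligand and KHF2 in toluene/H2O then returns to the route at 7.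

Step 11 (Suzuki coupling). The biaryl bond is flanked by the 2-aryl group, the peri bromine and the branched ortho substituent, so boronate transfer may be too slow and protodeboronation may win. The fallback is a base-free Stille union through a tin partner. It sets out from 13 and 20: Pd(PPh3)4, Me3SnSnMe3 and LiCl in dioxane at 100 °C give {(2S)-2-[2,4-bis(benzyloxy)-6-(trimethylstannyl)phenyl]-2-[4-(benzyloxy)phenyl]ethoxy}(tert-butyl)dimethylsilane F4; coupling of F4 with 20 using Pd2(dba)3, tri(2-furyl)phosphine and CuI in DMF at 60 °C comes back to the route at 21.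

Step 15 (ring closure on the labile aldehyde). Aldehyde 24 can enolise and lose ee before the arylchromium adds, and the unreactive biaryl rotamer may cyclise slowly. The fallback never passes through an acyclic carbonyl compound: the nitro group is kept and used as the C9 nucleophile. It sets out from 7 and 20: Miyaura borylation of 7 (B2pin2, Pd(dppf)Cl2, KOAc) gives 2-{3,5-bis(benzyloxy)-2-[(1S)-1-[4-(benzyloxy)phenyl]-2-nitroethyl]phenyl}-4,4,5,5-tetramethyl-1,3,2-dioxaborolane F5; Suzuki coupling with 20 (Pd(dppf)Cl2, Cs2CO3) gives 3-{3,5-bis(benzyloxy)-2-[(1S)-1-[4-(benzyloxy)phenyl]-2-nitroethyl]phenyl}-6-(benzyloxy)-2-[4-(benzyloxy)phenyl]-4-bromo-1-benzofuran F6; intramolecular palladium-catalysed nitronate arylation (Pd2(dba)3, 2-dicyclohexylphosphino-2',4',6'-triisopropylbiphenyl, Cs2CO3, dioxane, 80 °C) gives the penta-O-benzyl C9-nitro analogue of 26 F7; a buffered reductive Nef reaction (NaOMe, then TiCl3 and NH4OAc in aqueous THF) comes back to the route at 27.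

Further compounds
F1 | step 2 | 2,4-bis(benzyloxy)-6-hydroxybenzaldehyde | O=Cc1c(O)cc(OCc2ccccc2)cc1OCc1ccccc1
F2 | step 2 | 3,5-bis(benzyloxy)-2-formylphenyl trifluoromethanesulfonate | O=Cc1c(OS(=O)(=O)C(F)(F)F)cc(OCc2ccccc2)cc1OCc1ccccc1
F3 | step 2 | 3,5-bis(benzyloxy)-2-[(E)-2-nitroethenyl]phenyl trifluoromethanesulfonate | [O-][N+](=O)/C=C/c1c(OS(=O)(=O)C(F)(F)F)cc(OCc2ccccc2)cc1OCc1ccccc1
F4 | step 11 | {(2S)-2-[2,4-bis(benzyloxy)-6-(trimethylstannyl)phenyl]-2-[4-(benzyloxy)phenyl]ethoxy}(tert-butyl)dimethylsilane | CC(C)(C)[Si](C)(C)OC[C@@H](c1ccc(OCc2ccccc2)cc1)c1c([Sn](C)(C)C)cc(OCc2ccccc2)cc1OCc1ccccc1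
F5 | step 15 | 2-{3,5-bis(benzyloxy)-2-[(1S)-1-[4-(benzyloxy)phenyl]-2-nitroethyl]phenyl}-4,4,5,5-tetramethyl-1,3,2-dioxaborolane | [O-][N+](=O)C[C@@H](c1ccc(OCc2ccccc2)cc1)c1c(B2OC(C)(C)C(C)(C)O2)cc(OCc2ccccc2)cc1OCc1ccccc1
F6 | step 15 | 3-{3,5-bis(benzyloxy)-2-[(1S)-1-[4-(benzyloxy)phenyl]-2-nitroethyl]phenyl}-6-(benzyloxy)-2-[4-(benzyloxy)phenyl]-4-bromo-1-benzofuran | [O-][N+](=O)C[C@@H](c1ccc(OCc2ccccc2)cc1)c1c(OCc2ccccc2)cc(OCc2ccccc2)cc1-c1c(-c2ccc(OCc3ccccc3)cc2)oc2cc(OCc3ccccc3)cc(Br)c12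
F7 | step 15 | penta-O-benzyl C9-nitro analogue of 26: NO2 in place of OH at C9, both epimers, S at C8 | [O-][N+](=O)C1c2cc(OCc3ccccc3)cc3oc(-c4ccc(OCc5ccccc5)cc4)c(c23)-c2cc(OCc3ccccc3)cc(OCc3ccccc3)c2[C@@H]1c1ccc(OCc2ccccc2)cc1
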